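Late in both runs E no longer moves, so what counts is where it stops, and eta is the flask asked about, followed so far.

common to all: X 52 µM

| charge | D | G | Q | temperature | remark | time |
|---|---|---|---|---|---|---|
| eta | 2 mM | 2 mM | 6 mM | 60 °C | the very flask that is asked about, followed so far |  |
| theta | 4 mM | 4 mM | 6 mM | 66 °C | run made earlier |  |
| flask | 2.0 mM | 2.0 mM | 6.00 mM | 60 °C |  | 40 min |

- eta (time / min: E / %): 2.00: 41.5; 6.00: 42.2; 12.0: 41.8; 15.0: 42.0; 25.0: 42.7; 30.0: 42.2; 40.0: 42.2
- theta (time / s: E / %): 12.0: 27.8; 25.0: 29.5; 40.0: 29.0; 50.0: 29.3; 60.0: 29.1; 80.0: 29.0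

(each reading ± 0.3 percentage points)

- X is single-handed; D and G are mirror images of each other, charged as a racemate, each of them at the stated concentration
- removed E is counted in
- the analysis behind the earlier runs scatters by 0.3 percentage points, standard deviation
- additions bring no volume worth counting

- violet: change nothing and wait 80 min more
- ochre: at 40 min add X, 100 % of the amount charged, then wait 80 min
- teal: at 40 min add Q, 100 % of the amount charged, then wait 80 min
- blue: at 40 min raise the temperature by 25 K, then wait 80 min
- grey: at 40 min take out 90 % of the E then present, then wait 80 min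

- E, in percent of the D and G together first charged, at 40 min
- which option adds most E ("none" when 2 percentage points or less is all one gets) (violet / ochre / teal / blue / grey / none)
- E present, with what was taken out counted in, in percent of the D and G together first charged, after ochre
- E present, with what was taken out counted in, in percent of the D and G together first charged, after teal

Reading the last rows against each other, eta ends at 1.69 mM of E and theta at 2.32 mM, from the same 6.00 mM of Q. E stays below that charge in eta, so I assume that Q goes two ways: with X and D into E, and by a first-order loss of its own. Dividing the two rates removes time and [Q], but not [X]: each D consumed costs one Q, plus w/[D] of Q lost, and [X] stands in the denominator of w, so I treat w as constant on the assumption that [X] stays as charged. Integrated until Q is spent, this reads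

[Q] charged = [E] + w·ln([D] charged/[D] final).

Eta leaves 0.312 mM of D on this count and gives 2.32 mM for w, the waste constant: the [D] at which Q is lost as fast as D consumes it. Theta reads 4.24 mM, larger in that hotter run, so I carry w at the temperature of eta.

Teal adds 6.00 mM of Q to eta. With [D] this low, the [D] term hardly counts, so [D] falls to about 0.0269 mM and E reaches 49.3 %, a gain of 7.1 percentage points. Violet, ochre, blue and grey bring no Q, so I expect no gain from them, and I choose teal.

The forecast differs. It gives 42.2 % now, ochre as best, 48.9 % after ochre and 42.2 % after teal, on the judgement “Dead catalyst fits better”.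

The flask gives 42.1 % now, and teal is best with 19 points added. Ochre ends at 42.1 %, and teal at 61.0 %, above my figure.

    Q + X + D → X + E (k = 5.63 × 10⁵ L² mol⁻² s⁻¹, Ea = 23.0 kJ mol⁻¹)
    Q + X + G → X + Z (k = 1.94 × 10⁵ L² mol⁻² s⁻¹, Ea = 25.0 kJ mol⁻¹)
    D ⇌ G (k = 0.0313 s⁻¹, Ea = 81.0 kJ mol⁻¹)
    Q → L (k = 2.65 × 10⁻⁴ s⁻¹, Ea = 95.0 kJ mol⁻¹)
    Q → J (k = 0.0680 s⁻¹, Ea = 75.0 kJ mol⁻¹)
    (constants at 60 °C)

At 42.1 % of E, eta holds Q at 0 % and X at 100 %. The neighbouring flask, charged with 2.4 mM of Q, holds Q at 0 % and X at 100 %, and its E of 21.1 % is 0.843 mM. For that E, the same equation with w asks for 2.11 mM of Q, against 2.4 mM charged. The same flask holds Z at 8.12 %, which is 0.325 mM.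

The readings stem from a simulated flask for an exercise, and the scatter is random.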